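Ring C is cut at both bonds of the C4 carbonyl, C4a–C4 and C4–C3. C4 becomes carbon monoxide, C4a an aryl iodide and C3 a boron-bearing methylene. Only one carbon (C3) separates C4 from the benzylic ether carbon C2, so the alkene to be hydroborated must be C2=C3 itself, i.e. the 1-phenylvinyl ether of 2-iodo-3,5-bis(prenyloxy)phenol. A 1-phenylallyl ether would hold one carbon too many and close a seven-membered benzoxepinone. Hydroboration and intramolecular carbonylative B-alkyl Suzuki–Miyaura coupling then build ring C in one flask. C2 is born in the hydroboration, so the flavanone is resolved by asymmetric transfer hydrogenation. A chelation-controlled Claisen–Cope relay of the 5-O-prenyl group to C8 completes the target.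

Key step: step 5

Remark: prenyl = 3-methylbut-2-enyl. Flavanone numbering (O1, C2, C3, C4, C4a, C5–C8, C8a) is used for the corresponding atoms of all intermediates.
Assumption: the sense of the resolution in step 6 follows from the usual behaviour of TsDPEN catalysts with chroman-4-ones ((R,R) gives the 4R carbinol) and from the 2,4-cis preference of flavanone reduction; if the other enantiomer reacts faster, the (S,S) catalyst is used.

Step 1
Reactants: 1 phloroglucinol (benzene-1,3,5-triol, anhydrous); 2 prenol (3-methylbut-2-en-1-ol, 2 equiv)
Product: 3 3,5-bis(prenyloxy)phenol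
Conditions: PPh3, DIAD (2.1 equiv each), THF, 0 °C → rt
Reagents that add atoms: prenol 2, CC(C)=CCO
Why: Mitsunobu etherification activates the allylic alcohol and lets the phenol attack through oxygen only, which avoids the C-prenylation that phloroglucinolate anions undergo with prenyl halides and base; the bis-ether is one member of a statistical set and is separated from mono- and tris-ether by chromatography, which is acceptable at the first step with cheap materials.

Step 2
Reactants: 3 3,5-bis(prenyloxy)phenol
Product: 4 2-iodo-3,5-bis(prenyloxy)phenol (iodine between the free hydroxyl and one prenyloxy group)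
Conditions: I2 (1.0 equiv), NaHCO3, THF–H2O, 0 °C
Reagents that add atoms: iodine, II
Why: Electrophilic aromatic iodination through the phenoxide: the phloroglucinol-type ring should take up I2 far faster than the prenyl alkenes, and substitution is expected next to the free hydroxyl (the two such positions are equivalent) rather than at the carbon walled in by two prenyloxy groups, as with resorcinol and 3,5-dialkoxyphenols under these conditions.

Step 3
Reactants: 4 2-iodo-3,5-bis(prenyloxy)phenol; 5 benzoyl chloride
Product: 6 2-iodo-3,5-bis(prenyloxy)phenyl benzoate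
Conditions: Et3N, DMAP (cat.), CH2Cl2, 0 °C → rt
Reagents that add atoms: benzoyl chloride 5, O=C(Cl)c1ccccc1
Why: DMAP-catalysed O-acylation of a phenol brings in C2 and ring B as a benzoyl group under conditions harmless to the aryl iodide and the prenyl ethers.

Step 4
Reactants: 6 2-iodo-3,5-bis(prenyloxy)phenyl benzoate
Product: 7 2-iodo-3,5-bis(prenyloxy)phenyl 1-phenylvinyl ether (achiral enol ether, ArO–C(Ph)=CH2)
Conditions: Cp2TiMe2 (2.5 equiv), toluene, 70 °C, dark; filtration through basic Al2O3
Reagents that add atoms: dimethyltitanocene Cp2TiMe2 (delivers CH2), C[Ti](C)(C1C=CC=C1)C1C=CC=C1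
Why: Petasis methylenation: thermally generated Cp2Ti=CH2 adds to the ester carbonyl and the oxatitanacyclobutane collapses to the enol ether, the standard way from aryl benzoates to 1-aryloxy-1-phenylethenes, and the neutral reagent leaves aryl iodide, aryl prenyl ethers and trisubstituted alkenes untouched; the new methylene is C3.

Step 5
Reactants: 7 2-iodo-3,5-bis(prenyloxy)phenyl 1-phenylvinyl ether; 8 9-BBN (9-borabicyclo[3.3.1]nonane); 9 carbon monoxide
Product: 11 rac-5,7-bis(prenyloxy)flavanone, via B-alkyl-9-BBN adduct 10 (not isolated)
Conditions: 8 (1.05 equiv B–H), THF, 0 °C → rt; then slow addition to PdCl2(dppf) (5 mol %), anhydrous K3PO4 (3 equiv), CO (1 atm), THF, rt → 40 °C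
Reagents that add atoms: carbon monoxide 9, [C-]#[O+]
Why: Proposed new method: 9-BBN adds syn to the C2=C3 enol-ether bond with boron on the unsubstituted C3 (steric demand and oxygen donation point the same way) to give 10, zerovalent palladium inserts into the C4a–I bond, CO inserts to give an aroylpalladium iodide, and phosphate-assisted transfer of C3 from boron followed by reductive elimination forms C4a–C4 and C4–C3. The closest known reaction types are the one-flask hydroboration and intramolecular carbonylative cross-coupling of alkene-tethered aryl or vinyl iodides to cyclic ketones, and the ordinary B-alkyl Suzuki–Miyaura coupling of beta-alkoxyalkyl-9-BBN reagents made from 1,1-disubstituted enol ethers; their union on a borane that carries an aryloxide beta to boron is what has not been shown. Ring C closes as a six-membered ring by reductive elimination from a seven-membered acyl–alkyl palladacycle (Pd, C4, C4a, C8a, O1, C2, C3). C2 is created when hydrogen is delivered to C2 of the flat enol ether; no chiral element is present, both faces react alike, and 11 is taken on as the racemate on purpose. Chemoselectivity of the hydroboration rests on the 1,1-disubstituted, donor-activated alkene reacting well ahead of the two trisubstituted prenyl alkenes, which are slowed further by their allylic oxygen, and on the use of one equivalent of B–H. CO uptake must beat direct C4a–C3 coupling to the 2-phenyl-2,3-dihydrobenzofuran, which the crowded, electron-rich, doubly ortho-oxygenated arylpalladium under CO favours, and ring closure must beat loss of aryloxide from the borate (to styrene and 4), which is why 10 is fed slowly into catalyst, anhydrous K3PO4 and CO at or near room temperature.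

Step 6
Reactants: 11 rac-5,7-bis(prenyloxy)flavanone
Product: 12 (2S)-5,7-bis(prenyloxy)flavanone
Conditions: RuCl(p-cymene)[(R,R)-TsDPEN] (1 mol %), HCO2H–Et3N (5:2), EtOAc, rt, stopped just past half conversion; chromatography
Reagents that add atoms: none
Why: Kinetic resolution by asymmetric transfer hydrogenation, a known way to enantiopure flavanones: the (R,R) catalyst builds a 4R carbinol, which is matched only with the 2R ketone because this pairing gives the favoured 2,4-cis flavanol, so the 2S ketone stays behind and its purity is raised by running slightly past half conversion, while the outer-sphere hydride transfer ignores the prenyl alkenes.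

Step 7
Reactants: 12 (2S)-5,7-bis(prenyloxy)flavanone
Product: 15 (2S)-5-hydroxy-7-prenyloxy-8-prenylflavanone (target), via ortho-dienone 13 (not isolated), via para-dienone 14 (not isolated)
Conditions: Eu(fod)3 (10 mol %), acid-free CHCl3, 60 °C, sealed vessel
Reagents that add atoms: none
Why: Lanthanide-catalysed aromatic Claisen–Cope relay known for 5-O-prenylflavanones: Eu(fod)3 is held between O5 and the C4 carbonyl oxygen, so only the 5-O-prenyl ether undergoes the [3,3] shift (to C6, since C4a is blocked), the crowded dienone 13 passes the group on to C8 by a second [3,3] shift and 14 enolises to the hydrogen-bonded 5-hydroxyl, whereas the unchelated 7-O-prenyl ether needs far higher temperature and C2 is safe in the neutral, base-free medium.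

Compound list
1 | phloroglucinol (benzene-1,3,5-triol) | Oc1cc(O)cc(O)c1 | starting material
2 | prenol (3-methylbut-2-en-1-ol) | CC(C)=CCO | starting material
3 | 3,5-bis(prenyloxy)phenol | CC(C)=CCOc1cc(O)cc(OCC=C(C)C)c1 | intermediate
4 | 2-iodo-3,5-bis(prenyloxy)phenol | CC(C)=CCOc1cc(O)c(I)c(OCC=C(C)C)c1 | intermediate
5 | benzoyl chloride | O=C(Cl)c1ccccc1 | starting material
6 | 2-iodo-3,5-bis(prenyloxy)phenyl benzoate | CC(C)=CCOc1cc(OC(=O)c2ccccc2)c(I)c(OCC=C(C)C)c1 | intermediate
7 | 2-iodo-3,5-bis(prenyloxy)phenyl 1-phenylvinyl ether | CC(C)=CCOc1cc(OC(=C)c2ccccc2)c(I)c(OCC=C(C)C)c1 | intermediate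
8 | 9-BBN (9-borabicyclo[3.3.1]nonane, used as its dimer) | B1C2CCCC1CCC2 | starting material
9 | carbon monoxide | [C-]#[O+] | starting material
10 | racemic 9-{2-[2-iodo-3,5-bis(prenyloxy)phenoxy]-2-phenylethyl}-9-borabicyclo[3.3.1]nonane (not isolated) | CC(C)=CCOc1cc(OC(CB2C3CCCC2CCC3)c2ccccc2)c(I)c(OCC=C(C)C)c1 | intermediate
11 | rac-5,7-bis(prenyloxy)flavanone | CC(C)=CCOc1cc(OCC=C(C)C)c2c(c1)OC(c1ccccc1)CC2=O | intermediate
12 | (2S)-5,7-bis(prenyloxy)flavanone | CC(C)=CCOc1cc(OCC=C(C)C)c2c(c1)O[C@H](c1ccccc1)CC2=O | intermediate
13 | (2S)-6-(2-methylbut-3-en-2-yl)-2-phenyl-7-prenyloxy-2,3-dihydrochromene-4,5(6H)-dione, ortho-dienone, C6 undefined (not isolated) | O=C1C[C@@H](c2ccccc2)OC2=C1C(=O)C(C(C)(C)C=C)C(OCC=C(C)C)=C2 | intermediate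
14 | (2S)-2-phenyl-8-prenyl-7-prenyloxy-2,3-dihydrochromene-4,5(8H)-dione, para-dienone, C8 undefined (not isolated) | O=C1C[C@@H](c2ccccc2)OC2=C1C(=O)C=C(OCC=C(C)C)C2CC=C(C)C | intermediate
15 | (2S)-5-hydroxy-7-prenyloxy-8-prenylflavanone | CC(C)=CCOc1cc(O)c2c(c1CC=C(C)C)O[C@H](c1ccccc1)CC2=O | target

Total step count: 7. Longest linear sequence: 7 (1 → 3 → 4 → 6 → 7 → 11 → 12 → 15).

Steps most likely to fail

1. Step 5 (Proposed new method). The borate formed from 10 and base may shed its aryloxide by beta-elimination faster than it hands C3 to palladium. Lesser threats are coupling without CO uptake, hydroboration of a prenyl alkene and palladium-induced ionisation of the prenyl ethers. The fallback uses known chemistry, sets out from 4 and comes back at 12, so steps 3 to 6 are bypassed.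
   - Commercial ethyl (R)-3-hydroxy-3-phenylpropanoate is converted with MeNHOMe·HCl and i-PrMgCl (THF, −10 °C) into (R)-3-hydroxy-N-methoxy-N-methyl-3-phenylpropanamide F1.
   - Mitsunobu etherification of 4 with this alcohol (PPh3, DIAD, toluene, 0 °C) inverts the carbinol carbon and should give (S)-3-[2-iodo-3,5-bis(prenyloxy)phenoxy]-N-methoxy-N-methyl-3-phenylpropanamide F2.
   - Iodine–lithium exchange (n-BuLi, THF, −78 °C) then triggers a Parham-type cyclisation of the aryllithium onto the Weinreb amide and gives 12 with C2 already fixed, so no resolution is needed.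

2. Step 6. Hydride transfer may be too slow or too unselective, because the C4 carbonyl is deactivated by two oxygen donors and shielded by the 5-O-prenyl group. Long contact with the amine could also open ring C. The fallback sets out from 11 and comes back at 12.
   - NaBH4 (MeOH–THF, 0 °C) reduces 11 to rac-2,4-cis-5,7-bis(prenyloxy)flavan-4-ol F3.
   - Acylative resolution with Candida antarctica lipase B and vinyl acetate (MTBE, 30 °C) should acetylate the 4R enantiomer, in line with the usual lipase preference for (R)-1-arylalkanols. This gives (2R,4R)-4-acetoxy-5,7-bis(prenyloxy)flavan F4 and leaves (2S,4S)-5,7-bis(prenyloxy)flavan-4-ol F5.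
   - The alcohol is separated and oxidised with Dess–Martin periodinane (NaHCO3, CH2Cl2, 0 °C) to 12.

3. Step 2. Iodination may take place at the carbon between the two ether groups, run on to a diiodide or engage a prenyl alkene. The fallback replaces electrophilic substitution by directed ortho-metalation, sets out from 3 and comes back at 4.
   - Et2NCOCl and K2CO3 (MeCN, reflux) give 3,5-bis(prenyloxy)phenyl N,N-diethylcarbamate F6.
   - Brief lithiation (s-BuLi, TMEDA, THF, −78 °C) at the position flanked by carbamate and ether, followed by I2, gives 2-iodo-3,5-bis(prenyloxy)phenyl N,N-diethylcarbamate F7.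
   - NaOH in refluxing EtOH removes the carbamate to give 4.

Further compounds
F1 | step 5 | (R)-3-hydroxy-N-methoxy-N-methyl-3-phenylpropanamide | O[C@@H](c1ccccc1)CC(=O)N(C)OC
F2 | step 5 | (S)-3-[2-iodo-3,5-bis(prenyloxy)phenoxy]-N-methoxy-N-methyl-3-phenylpropanamide | CC(C)=CCOc1cc(O[C@H](c2ccccc2)CC(=O)N(C)OC)c(I)c(OCC=C(C)C)c1
F3 | step 6 | rac-2,4-cis-5,7-bis(prenyloxy)flavan-4-ol (both enantiomers written) | CC(C)=CCOc1cc(OCC=C(C)C)c2c(c1)O[C@H](c1ccccc1)C[C@@H]2O.CC(C)=CCOc1cc(OCC=C(C)C)c2c(c1)O[C@@H](c1ccccc1)C[C@H]2O
F4 | step 6 | (2R,4R)-4-acetoxy-5,7-bis(prenyloxy)flavan | CC(C)=CCOc1cc(OCC=C(C)C)c2c(c1)O[C@@H](c1ccccc1)C[C@H]2OC(C)=O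
F5 | step 6 | (2S,4S)-5,7-bis(prenyloxy)flavan-4-ol | CC(C)=CCOc1cc(OCC=C(C)C)c2c(c1)O[C@H](c1ccccc1)C[C@@H]2O
F6 | step 2 | 3,5-bis(prenyloxy)phenyl N,N-diethylcarbamate | CCN(CC)C(=O)Oc1cc(OCC=C(C)C)cc(OCC=C(C)C)c1
F7 | step 2 | 2-iodo-3,5-bis(prenyloxy)phenyl N,N-diethylcarbamate | CCN(CC)C(=O)Oc1cc(OCC=C(C)C)cc(OCC=C(C)C)c1I
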